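**Retrosynthetic overview** (germacrane numbering: ring C1–C10, lactone C11–C13, C14 = Me on C10, C15 = Me on C4)
1. Target ⇐ TBS ether 27 ⇐ ring-closing metathesis at C1=C2 of diene lactone 26; the ten-membered carbocycle is formed last.
2. 26 ⇐ C8 angeloylation of diol 25 ⇐ cis-α-methylene-γ-butyrolactone 24, formed first by indium Barbier allylation/lactonisation (C6–C7 bond) of fragment A with fragment B.
3. Fragment A (Z-enal 9, C2–C6): crotonaldehyde + methyl propiolate; C3 by Sharpless kinetic resolution; 4Z olefin by syn-carbocupration.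
4. Fragment B (bromide 20, C7–C10, C1, C11–C13): (R)-linalool supplies C10; C8 by L-proline α-aminoxylation; Morita–Baylis–Hillman reaction, then SN2′ bromination.
5. Ring order: lactone (step 16), then carbocycle (step 19).

Assumption: the target is taken exactly as the SMILES reads, i.e. a 6,7-cis-fused lactone with 3S,6S,7R,8R,10R and 1E,4Z geometry; commercial (R)-(−)-linalool of high ee is used.

**Fragment A**

Step 1
Reactants: 1 (E)-crotonaldehyde; 2 methyl propiolate
Product: 4 rac-methyl (5E)-4-hydroxyhept-5-en-2-ynoate, via lithium methyl propiolate 3 (not isolated)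
Conditions: LiN(SiMe3)2, THF, −78 °C; then 1, −78 °C; AcOH quench at −78 °C
Reagents that add atoms: none
Why: 1,2-addition of the lithium acetylide to the enal carbonyl at −78 °C (acetylide addition) gives the racemic propargylic/allylic alcohol, and no stereocontrol is needed yet.

Step 2
Reactants: 4 rac-methyl (5E)-4-hydroxyhept-5-en-2-ynoate
Product: 5 methyl (4S,5E)-4-hydroxyhept-5-en-2-ynoate
Conditions: Ti(OiPr)4 (0.2 equiv), L-(+)-diisopropyl tartrate (0.25 equiv), t-BuOOH (0.6 equiv), 4 Å MS, CH2Cl2, −20 °C (recovered alcohol, at most about 45%)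
Reagents that add atoms: none
Why: Sharpless kinetic resolution, in which L-(+)-tartrate epoxidises the (4R)-enantiomer fast on its (E)-propenyl group and leaves the (4S)-enantiomer (S because alkynyl outranks alkenyl), which sets C3 of the target.

Step 3
Reactants: 5 methyl (4S,5E)-4-hydroxyhept-5-en-2-ynoate
Product: 6 methyl (4S,5E)-4-[(tert-butyldimethylsilyl)oxy]hept-5-en-2-ynoate
Conditions: TBSOTf, 2,6-lutidine, CH2Cl2, −78 °C
Reagents that add atoms: tert-butyldimethylsilyl triflate, CC(C)(C)[Si](C)(C)OS(=O)(=O)C(F)(F)F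
Why: Low-temperature silylation with a hindered base protects the carbinol without base-induced isomerisation of the γ-hydroxy ynoate.

Step 4
Reactants: 6 methyl (4S,5E)-4-[(tert-butyldimethylsilyl)oxy]hept-5-en-2-ynoate
Product: 7 methyl (2Z,4S,5E)-4-[(tert-butyldimethylsilyl)oxy]-3-methylhepta-2,5-dienoate
Conditions: Me2CuLi (from MeLi and CuI), THF, −78 °C; MeOH quench at −78 °C, then aq. NH4Cl
Reagents that add atoms: lithium dimethylcuprate, [Li+].C[Cu-]C
Why: syn-Carbocupration of the ynoate with cold protonation places methyl and hydrogen cis, so the ester and the carbinol carbon end up cis (2Z), which fixes the 4Z olefin of the target.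

Step 5
Reactants: 7 methyl (2Z,4S,5E)-4-[(tert-butyldimethylsilyl)oxy]-3-methylhepta-2,5-dienoate
Product: 8 (2Z,4S,5E)-4-[(tert-butyldimethylsilyl)oxy]-3-methylhepta-2,5-dien-1-ol
Conditions: iBu2AlH (2.5 equiv), CH2Cl2, −78 °C; aq. potassium sodium tartrate
Reagents that add atoms: none
Why: Hydride reduction of the conjugated ester to the allylic alcohol at −78 °C leaves the silyl ether and both olefin geometries untouched.

Step 6
Reactants: 8 (2Z,4S,5E)-4-[(tert-butyldimethylsilyl)oxy]-3-methylhepta-2,5-dien-1-ol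
Product: 9 (2Z,4S,5E)-4-[(tert-butyldimethylsilyl)oxy]-3-methylhepta-2,5-dienal
Conditions: Dess–Martin periodinane, NaHCO3, CH2Cl2, 0 °C
Reagents that add atoms: none
Why: Buffered Dess–Martin oxidation gives the (Z)-enal under neutral conditions that do not isomerise it to the (E)-enal.

**Fragment B**

Step 7
Reactants: 10 (R)-(−)-linalool
Product: 11 (3R)-3,7-dimethyl-3-[(triethylsilyl)oxy]octa-1,6-diene
Conditions: TESOTf, 2,6-lutidine, CH2Cl2, 0 °C
Reagents that add atoms: triethylsilyl triflate, CC[Si](CC)(CC)OS(=O)(=O)C(F)(F)F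
Why: Silyl triflate silylation protects the hindered tertiary allylic alcohol so that the later aldehyde cannot close to a lactol; C10 of the target comes unchanged from the chiral pool.

Step 8
Reactants: 11 (3R)-3,7-dimethyl-3-[(triethylsilyl)oxy]octa-1,6-diene
Product: 12 (4R)-4-methyl-4-[(triethylsilyl)oxy]hex-5-enal
Conditions: O3 (1 equiv, Sudan Red 7B end point), CH2Cl2, pyridine (cat.), −78 °C; then Me2S
Reagents that add atoms: ozone, [O-][O+]=O
Why: Chemoselective ozonolysis, because the electron-rich trisubstituted olefin reacts far faster than the hindered monosubstituted vinyl group.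

Step 9
Reactants: 12 (4R)-4-methyl-4-[(triethylsilyl)oxy]hex-5-enal
Product: 14 (2R,4R)-2-(anilinooxy)-4-methyl-4-[(triethylsilyl)oxy]hex-5-en-1-ol, via α-anilinooxy aldehyde 13 (not isolated)
Conditions: PhNO, L-proline (20 mol%), CHCl3, 4 °C; then NaBH4, EtOH, 0 °C
Reagents that add atoms: nitrosobenzene, O=Nc1ccccc1
Why: Proline-catalysed α-aminoxylation (nitroso aldol through the enamine, with the carboxylic acid delivering PhNO) sets C8 of the target as 2R under catalyst control with L-proline, and NaBH4 reduces the labile aldehyde in the same pot.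

Step 10
Reactants: 14 (2R,4R)-2-(anilinooxy)-4-methyl-4-[(triethylsilyl)oxy]hex-5-en-1-ol
Product: 15 (2R,4R)-4-methyl-4-[(triethylsilyl)oxy]hex-5-ene-1,2-diol
Conditions: CuSO4·5H2O (0.3 equiv), MeOH, 0 °C to rt
Reagents that add atoms: none
Why: CuSO4-mediated N–O bond cleavage frees the secondary alcohol without touching the stereocentres or the tertiary silyl ether.

Step 11
Reactants: 15 (2R,4R)-4-methyl-4-[(triethylsilyl)oxy]hex-5-ene-1,2-diol
Product: 16 (2R,4R)-4-methyl-1,2,4-tris[(triethylsilyl)oxy]hex-5-ene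
Conditions: TESCl (2.4 equiv), imidazole, DMAP (cat.), CH2Cl2, 0 °C to rt
Reagents that add atoms: chlorotriethylsilane, CC[Si](Cl)(CC)CC
Why: Standard silylation of the primary and secondary hydroxyls.

Step 12
Reactants: 16 (2R,4R)-4-methyl-1,2,4-tris[(triethylsilyl)oxy]hex-5-ene
Product: 17 (2R,4R)-4-methyl-2,4-bis[(triethylsilyl)oxy]hex-5-enal
Conditions: (COCl)2, DMSO, CH2Cl2, −78 to −40 °C; then Et3N, −78 to 0 °C
Reagents that add atoms: none
Why: Under Swern conditions a primary triethylsilyl ether is cleaved and oxidised directly to the aldehyde while secondary and tertiary triethylsilyl ethers survive, and the α-stereocentre is not epimerised at low temperature.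

Step 13
Reactants: 17 (2R,4R)-4-methyl-2,4-bis[(triethylsilyl)oxy]hex-5-enal; 18 methyl acrylate
Product: 19 methyl (3RS,4R,6R)-3-hydroxy-6-methyl-2-methylidene-4,6-bis[(triethylsilyl)oxy]oct-7-enoate
Conditions: DABCO (1 equiv), neat 18 (10 equiv), MeOH (cat.), rt, 4–6 d
Reagents that add atoms: none
Why: Morita–Baylis–Hillman reaction of the activated α-silyloxy aldehyde; the new carbinol centre forms as a mixture that the next step erases.

Step 14
Reactants: 19 methyl (3RS,4R,6R)-3-hydroxy-6-methyl-2-methylidene-4,6-bis[(triethylsilyl)oxy]oct-7-enoate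
Product: 20 methyl (2Z,4R,6R)-2-(bromomethyl)-6-methyl-4,6-bis[(triethylsilyl)oxy]octa-2,7-dienoate
Conditions: NBS, Me2S, CH2Cl2, 0 °C to rt
Reagents that add atoms: N-bromosuccinimide, O=C1CCC(=O)N1Br
Why: Corey–Kim-type activation followed by SN2′ attack of bromide transposes the allylic system to the favoured (Z)-2-(bromomethyl)enoate (C8 cis to CH2Br) from both carbinol epimers.

**Acylating agent**

Step 15
Reactants: 21 angelic acid
Product: 22 (2Z)-2-methylbut-2-enoic 2,4,6-trichlorobenzoic anhydride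
Conditions: 2,4,6-Cl3C6H2COCl, Et3N, toluene, rt; filtered solution used directly
Reagents that add atoms: 2,4,6-trichlorobenzoyl chloride, O=C(Cl)c1c(Cl)cc(Cl)cc1Cl
Why: Yamaguchi-type mixed anhydride formation activates angelic acid without Z to E isomerisation.

**Coupling and endgame**

Step 16
Reactants: 9 (2Z,4S,5E)-4-[(tert-butyldimethylsilyl)oxy]-3-methylhepta-2,5-dienal; 20 methyl (2Z,4R,6R)-2-(bromomethyl)-6-methyl-4,6-bis[(triethylsilyl)oxy]octa-2,7-dienoate
Product: 24 (4S,5S)-5-[(1Z,3S,4E)-3-[(tert-butyldimethylsilyl)oxy]-2-methylhexa-1,4-dien-1-yl]-3-methylidene-4-[(1R,3R)-3-methyl-1,3-bis(triethylsilyloxy)pent-4-en-1-yl]oxolan-2-one, via open-chain hydroxy ester 23 (not isolated)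
Conditions: In powder, THF/H2O (1:1), rt; then PPTS (cat.), toluene, 40 °C
Reagents that add atoms: none
Why: Barbier allylation through a Zimmerman–Traxler chair, in which the (Z)-allylindium gives the syn adduct that closes to the cis-lactone, and the C8 centre selects the face (C8–H eclipsing C7=C11 to avoid A(1,3) strain, aldehyde anti to the C9 chain, silyloxy outside), setting C6 (S) and C7 as in the target (C7 reads S here only because the silicon on O8 changes the CIP ranking).

Step 17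
Reactants: 24 bis(triethylsilyl) lactone
Product: 25 (4R,5S)-5-[(1Z,3S,4E)-3-[(tert-butyldimethylsilyl)oxy]-2-methylhexa-1,4-dien-1-yl]-4-[(1R,3R)-1,3-dihydroxy-3-methylpent-4-en-1-yl]-3-methylideneoxolan-2-one
Conditions: HF·pyridine, pyridine, THF, 0 °C (monitored)
Reagents that add atoms: none
Why: Buffered HF·pyridine removes the two triethylsilyl ethers much faster than the secondary tert-butyldimethylsilyl ether (selective desilylation).

Step 18
Reactants: 25 diol lactone; 22 (2Z)-2-methylbut-2-enoic 2,4,6-trichlorobenzoic anhydride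
Product: 26 (1R,3R)-1-[(2S,3R)-2-[(1Z,3S,4E)-3-[(tert-butyldimethylsilyl)oxy]-2-methylhexa-1,4-dien-1-yl]-4-methylidene-5-oxooxolan-3-yl]-3-hydroxy-3-methylpent-4-en-1-yl (2Z)-2-methylbut-2-enoate
Conditions: 22 (3 equiv), Et3N, toluene, 75 °C, no DMAP
Reagents that add atoms: none
Why: DMAP-free Yamaguchi esterification transfers the angeloyl group from its unhindered carbonyl to the secondary C8 hydroxyl only (the tertiary C10 hydroxyl is inert) and keeps the Z geometry of the angelate.

Step 19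
Reactants: 26 diene lactone angelate
Product: 27 (3aR,4R,6R,7E,9S,10Z,11aS)-9-[(tert-butyldimethylsilyl)oxy]-6-hydroxy-6,10-dimethyl-3-methylidene-2-oxo-2,3,3a,4,5,6,9,11a-octahydrocyclodeca[b]furan-4-yl (2Z)-2-methylbut-2-enoate
Conditions: RuCl2(PCy3)2(=CHPh) (first-generation Grubbs catalyst, 20 mol% in portions), CH2Cl2 (1 mM), 40 °C
Reagents that add atoms: none
Why: Ring-closing metathesis in which the first-generation catalyst initiates at the C10 vinyl (helped by the free tertiary allylic hydroxyl), ignores the 1,1-disubstituted α-methylene lactone and the angelate, and closes onto the propenyl group with loss of propene; the cis-lactone and the Z-olefin pre-organise the chain and the E-olefin is expected because the Z-isomer would eclipse the C3 silyloxy and C10 substituents across the ring.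

Step 20
Reactants: 27 macrocyclic TBS ether
Product: 28 CNP0262559.7, (3aR,4R,6R,7E,9S,10Z,11aS)-6,9-dihydroxy-6,10-dimethyl-3-methylidene-2-oxo-2,3,3a,4,5,6,9,11a-octahydrocyclodeca[b]furan-4-yl (2Z)-2-methylbut-2-enoate
Conditions: HF·pyridine, THF, 0 °C to rt
Reagents that add atoms: none
Why: Fluoride-mediated desilylation under mildly acidic conditions leaves the α-methylene lactone, the angelate and the allylic alcohols intact and gives the target.

**Compound list**
1 | (E)-crotonaldehyde | C/C=C/C=O | starting material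
2 | methyl propiolate | C#CC(=O)OC | starting material
3 | lithium methyl propiolate | [Li]C#CC(=O)OC | intermediate
4 | rac-methyl (5E)-4-hydroxyhept-5-en-2-ynoate | C/C=C/C(O)C#CC(=O)OC | intermediate
5 | methyl (4S,5E)-4-hydroxyhept-5-en-2-ynoate | COC(=O)C#C[C@@H](O)/C=C/C | intermediate
6 | methyl (4S,5E)-4-[(tert-butyldimethylsilyl)oxy]hept-5-en-2-ynoate | COC(=O)C#C[C@@H](O[Si](C)(C)C(C)(C)C)/C=C/C | intermediate
7 | methyl (2Z,4S,5E)-4-[(tert-butyldimethylsilyl)oxy]-3-methylhepta-2,5-dienoate | COC(=O)/C=C(/C)[C@@H](O[Si](C)(C)C(C)(C)C)/C=C/C | intermediate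
8 | (2Z,4S,5E)-4-[(tert-butyldimethylsilyl)oxy]-3-methylhepta-2,5-dien-1-ol | OC/C=C(/C)[C@@H](O[Si](C)(C)C(C)(C)C)/C=C/C | intermediate
9 | (2Z,4S,5E)-4-[(tert-butyldimethylsilyl)oxy]-3-methylhepta-2,5-dienal (fragment A) | O=C/C=C(/C)[C@@H](O[Si](C)(C)C(C)(C)C)/C=C/C | intermediate
10 | (R)-(−)-linalool | CC(C)=CCC[C@@](C)(O)C=C | starting material
11 | (3R)-3,7-dimethyl-3-[(triethylsilyl)oxy]octa-1,6-diene | CC(C)=CCC[C@@](C)(O[Si](CC)(CC)CC)C=C | intermediate
12 | (4R)-4-methyl-4-[(triethylsilyl)oxy]hex-5-enal | O=CCC[C@@](C)(O[Si](CC)(CC)CC)C=C | intermediate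
13 | (2R,4R)-2-(anilinooxy)-4-methyl-4-[(triethylsilyl)oxy]hex-5-enal | O=C[C@H](ONc1ccccc1)C[C@@](C)(O[Si](CC)(CC)CC)C=C | intermediate
14 | (2R,4R)-2-(anilinooxy)-4-methyl-4-[(triethylsilyl)oxy]hex-5-en-1-ol | OC[C@H](ONc1ccccc1)C[C@@](C)(O[Si](CC)(CC)CC)C=C | intermediate
15 | (2R,4R)-4-methyl-4-[(triethylsilyl)oxy]hex-5-ene-1,2-diol | OC[C@H](O)C[C@@](C)(O[Si](CC)(CC)CC)C=C | intermediate
16 | (2R,4R)-4-methyl-1,2,4-tris[(triethylsilyl)oxy]hex-5-ene | CC[Si](CC)(CC)OC[C@H](O[Si](CC)(CC)CC)C[C@@](C)(O[Si](CC)(CC)CC)C=C | intermediate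
17 | (2R,4R)-4-methyl-2,4-bis[(triethylsilyl)oxy]hex-5-enal | O=C[C@H](O[Si](CC)(CC)CC)C[C@@](C)(O[Si](CC)(CC)CC)C=C | intermediate
18 | methyl acrylate | C=CC(=O)OC | starting material
19 | methyl (3RS,4R,6R)-3-hydroxy-6-methyl-2-methylidene-4,6-bis[(triethylsilyl)oxy]oct-7-enoate | COC(=O)C(=C)C(O)[C@H](O[Si](CC)(CC)CC)C[C@@](C)(O[Si](CC)(CC)CC)C=C | intermediate
20 | methyl (2Z,4R,6R)-2-(bromomethyl)-6-methyl-4,6-bis[(triethylsilyl)oxy]octa-2,7-dienoate (fragment B) | COC(=O)/C(CBr)=C/[C@H](O[Si](CC)(CC)CC)C[C@@](C)(O[Si](CC)(CC)CC)C=C | intermediate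
21 | angelic acid, (2Z)-2-methylbut-2-enoic acid | C/C=C(/C)C(=O)O | starting material
22 | (2Z)-2-methylbut-2-enoic 2,4,6-trichlorobenzoic anhydride | C/C=C(/C)C(=O)OC(=O)c1c(Cl)cc(Cl)cc1Cl | intermediate
23 | methyl (3S,4S,5Z,7S,8E)-7-[(tert-butyldimethylsilyl)oxy]-4-hydroxy-6-methyl-2-methylidene-3-[(1R,3R)-3-methyl-1,3-bis(triethylsilyloxy)pent-4-en-1-yl]deca-5,8-dienoate | COC(=O)C(=C)[C@@H]([C@@H](O)/C=C(/C)[C@@H](O[Si](C)(C)C(C)(C)C)/C=C/C)[C@H](O[Si](CC)(CC)CC)C[C@@](C)(O[Si](CC)(CC)CC)C=C | intermediate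
24 | (4S,5S)-5-[(1Z,3S,4E)-3-[(tert-butyldimethylsilyl)oxy]-2-methylhexa-1,4-dien-1-yl]-3-methylidene-4-[(1R,3R)-3-methyl-1,3-bis(triethylsilyloxy)pent-4-en-1-yl]oxolan-2-one | C=C1C(=O)O[C@@H](/C=C(/C)[C@@H](O[Si](C)(C)C(C)(C)C)/C=C/C)[C@H]1[C@H](O[Si](CC)(CC)CC)C[C@@](C)(O[Si](CC)(CC)CC)C=C | intermediate
25 | (4R,5S)-5-[(1Z,3S,4E)-3-[(tert-butyldimethylsilyl)oxy]-2-methylhexa-1,4-dien-1-yl]-4-[(1R,3R)-1,3-dihydroxy-3-methylpent-4-en-1-yl]-3-methylideneoxolan-2-one | C=C1C(=O)O[C@@H](/C=C(/C)[C@@H](O[Si](C)(C)C(C)(C)C)/C=C/C)[C@H]1[C@H](O)C[C@@](C)(O)C=C | intermediate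
26 | (1R,3R)-1-[(2S,3R)-2-[(1Z,3S,4E)-3-[(tert-butyldimethylsilyl)oxy]-2-methylhexa-1,4-dien-1-yl]-4-methylidene-5-oxooxolan-3-yl]-3-hydroxy-3-methylpent-4-en-1-yl (2Z)-2-methylbut-2-enoate | C=C1C(=O)O[C@@H](/C=C(/C)[C@@H](O[Si](C)(C)C(C)(C)C)/C=C/C)[C@H]1[C@H](OC(=O)/C(C)=C\C)C[C@@](C)(O)C=C | intermediate
27 | (3aR,4R,6R,7E,9S,10Z,11aS)-9-[(tert-butyldimethylsilyl)oxy]-6-hydroxy-6,10-dimethyl-3-methylidene-2-oxo-2,3,3a,4,5,6,9,11a-octahydrocyclodeca[b]furan-4-yl (2Z)-2-methylbut-2-enoate | C=C1C(=O)O[C@H]2/C=C(/C)[C@@H](O[Si](C)(C)C(C)(C)C)/C=C/[C@](C)(O)C[C@@H](OC(=O)/C(C)=C\C)[C@@H]12 | intermediate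
28 | CNP0262559.7, (3aR,4R,6R,7E,9S,10Z,11aS)-6,9-dihydroxy-6,10-dimethyl-3-methylidene-2-oxo-2,3,3a,4,5,6,9,11a-octahydrocyclodeca[b]furan-4-yl (2Z)-2-methylbut-2-enoate | C=C1C(=O)O[C@H]2/C=C(/C)[C@@H](O)/C=C/[C@](C)(O)C[C@@H](OC(=O)/C(C)=C\C)[C@@H]12 | target

**Step count and risks**

Total: 20 steps. Longest linear sequence: 13 steps (steps 7–14, then 16–20); the fragment A branch is 6 steps and the acylating agent 1 step.

Most likely to fail:

Step 19 (ring-closing metathesis). The ten-membered ring is strained, the E/Z outcome is not secured, and a more active catalyst could instead close a six-membered ring onto the α-methylene group. The fallback sets out from 26 and masks the exocyclic methylene by conjugate addition of Me2NH (THF, 0 °C) to give the dimethylamine adduct F4. Its camphorsulfonate salt is cyclised with the second-generation Grubbs catalyst RuCl2(PCy3)(H2IMes)(=CHPh) in toluene at 80 °C, where metathesis is reversible and the olefin geometry can equilibrate, giving the macrocyclic amine adduct F5. Quaternisation with MeI gives the trimethylammonium iodide F6, and NaHCO3 eliminates trimethylamine to restore the methylene group, returning to the route at 27.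

Step 16 (Barbier coupling). The syn (cis-lactone) outcome is well founded, but the face selection by the C8 silyloxy centre rests on a model and could be low or reversed. The fallback sets out from 19 and replaces substrate control by catalyst control. Acetylation (Ac2O, DMAP) gives the allylic acetate F1, and CuCl-catalysed SN2′ borylation with B2pin2 gives the allylboronate F2, which has the same olefin geometry as 20. A chiral phosphoric acid (the TRIP enantiomer that is matched to the required aldehyde face) then catalyses the allylboration of 9 through a closed six-membered transition state. This returns to the route at hydroxy ester 23, which lactonises to 24 as in step 16.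

Step 18 (angeloylation). Heating the free C8 alcohol next to the lactone risks translactonisation to the 8,12-lactone, and the angelate can isomerise to the tiglate. The fallback sets out from 25 and builds the Z-olefin on the ester instead of transferring it. Coupling with 2-(diphenoxyphosphoryl)propanoic acid (EDC·HCl, rt) gives the phosphonate ester F3. A Z-selective Horner–Wadsworth–Emmons olefination of Ando type with acetaldehyde (NaI, DBU, THF, −78 to 0 °C) then forms the (2Z)-2-methylbut-2-enoate, returning to the route at 26.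

**Further compounds**
F1 | step 16 | methyl (4R,6R)-3-acetoxy-6-methyl-2-methylidene-4,6-bis[(triethylsilyl)oxy]oct-7-enoate | COC(=O)C(=C)C(OC(C)=O)[C@H](O[Si](CC)(CC)CC)C[C@@](C)(O[Si](CC)(CC)CC)C=C
F2 | step 16 | methyl (2E,4R,6R)-6-methyl-2-[(4,4,5,5-tetramethyl-1,3,2-dioxaborolan-2-yl)methyl]-4,6-bis[(triethylsilyl)oxy]octa-2,7-dienoate | COC(=O)/C(CB1OC(C)(C)C(C)(C)O1)=C/[C@H](O[Si](CC)(CC)CC)C[C@@](C)(O[Si](CC)(CC)CC)C=C
F3 | step 18 | (1R,3R)-1-[(2S,3R)-2-[(1Z,3S,4E)-3-[(tert-butyldimethylsilyl)oxy]-2-methylhexa-1,4-dien-1-yl]-4-methylidene-5-oxooxolan-3-yl]-3-hydroxy-3-methylpent-4-en-1-yl 2-(diphenoxyphosphoryl)propanoate | C=C1C(=O)O[C@@H](/C=C(/C)[C@@H](O[Si](C)(C)C(C)(C)C)/C=C/C)[C@H]1[C@H](OC(=O)C(C)P(=O)(Oc1ccccc1)Oc1ccccc1)C[C@@](C)(O)C=C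
F4 | step 19 | dimethylamine adduct of 26, (1R,3R)-1-[(2S,3R)-2-[(1Z,3S,4E)-3-[(tert-butyldimethylsilyl)oxy]-2-methylhexa-1,4-dien-1-yl]-4-[(dimethylamino)methyl]-5-oxooxolan-3-yl]-3-hydroxy-3-methylpent-4-en-1-yl (2Z)-2-methylbut-2-enoate | CN(C)CC1C(=O)O[C@@H](/C=C(/C)[C@@H](O[Si](C)(C)C(C)(C)C)/C=C/C)[C@H]1[C@H](OC(=O)/C(C)=C\C)C[C@@](C)(O)C=C
F5 | step 19 | (3aR,4R,6R,7E,9S,10Z,11aS)-9-[(tert-butyldimethylsilyl)oxy]-3-[(dimethylamino)methyl]-6-hydroxy-6,10-dimethyl-2-oxo-2,3,3a,4,5,6,9,11a-octahydrocyclodeca[b]furan-4-yl (2Z)-2-methylbut-2-enoate | CN(C)CC1C(=O)O[C@H]2/C=C(/C)[C@@H](O[Si](C)(C)C(C)(C)C)/C=C/[C@](C)(O)C[C@@H](OC(=O)/C(C)=C\C)[C@@H]12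
F6 | step 19 | trimethylammonium iodide of F5 | C[N+](C)(C)CC1C(=O)O[C@H]2/C=C(/C)[C@@H](O[Si](C)(C)C(C)(C)C)/C=C/[C@](C)(O)C[C@@H](OC(=O)/C(C)=C\C)[C@@H]12.[I-]
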